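**Retrosynthetic overview**

- The route rests on ring B, a 1,3,4-trisubstituted benzene: C1' is bonded to chromone C2, C3' carries the chiral hydroxyalkyl chain and C4' the phenolic oxygen. This is the C3-alkyl/C4-alkoxy pattern of a 2-pyrone (its C3–C6) joined to two alkyne carbons.
- Last disconnections: hydrogenolysis of three benzyl ethers and desilylation at O7; then ring B is taken apart across C1'–C6' and C2'–C3' into a 2-ethynylchromone (rings A and C) and a 3-alkyl-4-benzyloxy-2-pyrone, with CO2 as the lost bridge.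
- Ethynylchromone: ring C is closed by oxalate Claisen condensation and cyclodehydration on an aryl benzyloxymethyl ketone. The ketone comes from directed ortho-lithiation of a MOM-protected phenol, itself from 3-hydroxy-4,5-dimethoxybenzaldehyde by Baeyer–Villiger oxidation. The ester is then taken to CH2OH, CHO and C≡CH.
- Pyrone: the (R)-Roche ester supplies the stereocentre; one-carbon homologation gives the (S)-iodide, which C-alkylates methyl acetoacetate. Dianion γ-formylation, lactonisation and O-benzylation follow.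
- Ring order: ring A is bought, ring C is closed in step 5, the pyrone ring in step 16, ring B last in step 18.

Key step: step 18

Remark: the extra stereocentres in the diketo ester, the alkylated acetoacetate, its formylation product and the bridged cycloadduct form without control and disappear on aromatisation, so they are drawn without configuration. The Weinreb amide of benzyloxyacetic acid is taken as a purchasable reagent.

**Route**

Step 1
Reactants: 1 3-hydroxy-4,5-dimethoxybenzaldehyde
Product: 2 3,4-dimethoxy-5-[(triisopropylsilyl)oxy]benzaldehyde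
Conditions: TIPSCl, imidazole, DMAP (cat.), DMF, rt
Reagents that add atoms: triisopropylsilyl chloride, CC(C)[Si](Cl)(C(C)C)C(C)C
Why: Routine silylation of a phenol; the bulky silyl ether is chosen because it later shields its own ortho position against lithiation and marks O7 for separate release.

Step 2
Reactants: 2 3,4-dimethoxy-5-[(triisopropylsilyl)oxy]benzaldehyde
Product: 4 3,4-dimethoxy-5-[(triisopropylsilyl)oxy]phenol, via aryl formate 3 (not isolated)
Conditions: mCPBA, CH2Cl2, 0 °C to rt; then MeOH, Et3N (cat.), rt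
Reagents that add atoms: 3-chloroperoxybenzoic acid, OOC(=O)c1cccc(Cl)c1
Why: Baeyer–Villiger (Dakin-type) oxidation in which the electron-rich aryl group with a para methoxy substituent migrates, followed by amine-catalysed methanolysis of the formate that should leave the aryl silyl ether intact.

Step 3
Reactants: 4 3,4-dimethoxy-5-[(triisopropylsilyl)oxy]phenol
Product: 5 1,2-dimethoxy-5-(methoxymethoxy)-3-[(triisopropylsilyl)oxy]benzene
Conditions: MOMCl, i-Pr2NEt, CH2Cl2, 0 °C to rt
Reagents that add atoms: chloromethyl methyl ether, COCCl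
Why: O-alkylation of the phenol installs the methoxymethyl acetal as ortho-directing group.

Step 4
Reactants: 5 1,2-dimethoxy-5-(methoxymethoxy)-3-[(triisopropylsilyl)oxy]benzene; 6 2-(benzyloxy)-N-methoxy-N-methylacetamide
Product: 8 2-(benzyloxy)-1-{2,3-dimethoxy-6-(methoxymethoxy)-4-[(triisopropylsilyl)oxy]phenyl}ethan-1-one, via aryllithium 7 (not isolated)
Conditions: n-BuLi, TMEDA, THF, −20 to 0 °C; then 6, −78 °C to rt; AcOH quench
Reagents that add atoms: none
Why: Directed ortho-metalation should occur only at the ring hydrogen flanked by the OMOM and OMe groups, the other being blocked by the bulky, non-coordinating silyl ether, and the aryllithium acylates the Weinreb amide through a chelated tetrahedral intermediate that prevents over-addition.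

Step 5
Reactants: 8 2-(benzyloxy)-1-{2,3-dimethoxy-6-(methoxymethoxy)-4-[(triisopropylsilyl)oxy]phenyl}ethan-1-one; 9 diethyl oxalate
Product: 11 ethyl 3-(benzyloxy)-5,6-dimethoxy-4-oxo-7-[(triisopropylsilyl)oxy]-4H-chromene-2-carboxylate, via diketo ester 10 (not isolated)
Conditions: LiN(SiMe3)2 (2.2 equiv), THF, −78 °C; 9, −78 to 0 °C; then 3 M aq. HCl, EtOH, 60 °C
Reagents that add atoms: none
Why: Crossed Claisen condensation of the ketone enolate with the non-enolisable oxalate is driven by deprotonation of the 1,3-dicarbonyl product, and acid then cleaves the MOM acetal so that the phenol closes ring C onto the keto ester carbonyl with loss of water (classical chromone-2-carboxylate synthesis).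

Step 6
Reactants: 11 ethyl 3-(benzyloxy)-5,6-dimethoxy-4-oxo-7-[(triisopropylsilyl)oxy]-4H-chromene-2-carboxylate
Product: 12 3-(benzyloxy)-2-(hydroxymethyl)-5,6-dimethoxy-7-[(triisopropylsilyl)oxy]-4H-chromen-4-one
Conditions: NaBH4, EtOH/THF, 0 °C
Reagents that add atoms: none
Why: The C2 ester is activated by the adjacent ring oxygen and enone and should be reduced by borohydride at 0 °C while the vinylogous ester carbonyl at C4 is left alone, as is known for chromone-2-carboxylates.

Step 7
Reactants: 12 3-(benzyloxy)-2-(hydroxymethyl)-5,6-dimethoxy-7-[(triisopropylsilyl)oxy]-4H-chromen-4-one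
Product: 13 3-(benzyloxy)-5,6-dimethoxy-4-oxo-7-[(triisopropylsilyl)oxy]-4H-chromene-2-carbaldehyde
Conditions: Dess–Martin periodinane, CH2Cl2, rt
Reagents that add atoms: none
Why: Dess–Martin oxidation converts the activated primary alcohol to the aldehyde under neutral conditions that tolerate the silyl and benzyl ethers.

Step 8
Reactants: 13 3-(benzyloxy)-5,6-dimethoxy-4-oxo-7-[(triisopropylsilyl)oxy]-4H-chromene-2-carbaldehyde
Product: 14 3-(benzyloxy)-2-ethynyl-5,6-dimethoxy-7-[(triisopropylsilyl)oxy]-4H-chromen-4-one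
Conditions: Me3SiCHN2, n-BuLi, THF, −78 °C; then 13, −78 to 0 °C; AcOH quench
Reagents that add atoms: (trimethylsilyl)diazomethane, C[Si](C)(C)C=[N+]=[N-]
Why: Colvin homologation, in which the lithiated silyl diazomethane adds to the aldehyde, Peterson elimination and loss of N2 give an alkylidene carbene, and 1,2-hydrogen shift gives the terminal alkyne; aprotic low-temperature conditions are chosen to spare the chromone and the aryl silyl ether.

Step 9
Reactants: 15 methyl (R)-3-hydroxy-2-methylpropanoate
Product: 16 methyl (R)-3-(benzyloxy)-2-methylpropanoate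
Conditions: BnOC(=NH)CCl3, TfOH (cat.), CH2Cl2/cyclohexane, 0 °C to rt
Reagents that add atoms: benzyl 2,2,2-trichloroacetimidate, N=C(OCc1ccccc1)C(Cl)(Cl)Cl
Why: Acid-catalysed imidate benzylation avoids base, so the β-hydroxy ester should neither eliminate nor epimerise and the chiral-pool stereocentre is kept.

Step 10
Reactants: 16 methyl (R)-3-(benzyloxy)-2-methylpropanoate
Product: 17 (S)-3-(benzyloxy)-2-methylpropan-1-ol
Conditions: LiAlH4, THF, 0 °C; aq. NaOH work-up
Reagents that add atoms: none
Why: Hydride reduction of the ester to the primary alcohol does not touch the stereocentre; the descriptor becomes S only because the CIP priorities change.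

Step 11
Reactants: 17 (S)-3-(benzyloxy)-2-methylpropan-1-ol
Product: 18 (R)-3-(benzyloxy)-2-methylpropanal
Conditions: Dess–Martin periodinane, CH2Cl2, 0 °C to rt; used crude at once
Reagents that add atoms: none
Why: Mild Dess–Martin oxidation gives the α-branched aldehyde, which is carried on without purification to limit epimerisation.

Step 12
Reactants: 18 (R)-3-(benzyloxy)-2-methylpropanal
Product: 19 (S)-{[(2-methylbut-3-en-1-yl)oxy]methyl}benzene
Conditions: Ph3PCH3Br, KN(SiMe3)2, THF, 0 °C; then 18, −78 to 0 °C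
Reagents that add atoms: methyltriphenylphosphonium bromide, C[P+](c1ccccc1)(c1ccccc1)c1ccccc1.[Br-]
Why: Wittig methylenation with the non-stabilised ylide at low temperature adds the missing chain carbon and should be fast enough to leave the α-stereocentre intact.

Step 13
Reactants: 19 (S)-{[(2-methylbut-3-en-1-yl)oxy]methyl}benzene
Product: 21 (S)-4-(benzyloxy)-3-methylbutan-1-ol, via alkylborane 20 (not isolated)
Conditions: 9-BBN, THF, 0 °C to rt; then NaOH, H2O2, 0 °C to rt
Reagents that add atoms: hydrogen peroxide, OO; 9-borabicyclo[3.3.1]nonane, B1C2CCCC1CCC2 (boron retained only in 20)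
Why: Anti-Markovnikov hydroboration with the bulky borane followed by oxidative C–B cleavage gives the primary alcohol without involving the stereocentre.

Step 14
Reactants: 21 (S)-4-(benzyloxy)-3-methylbutan-1-ol
Product: 22 (S)-{[(4-iodo-2-methylbutoxy)methyl]}benzene
Conditions: I2, PPh3, imidazole, CH2Cl2, 0 °C to rt
Reagents that add atoms: iodine, II
Why: Appel-type iodination converts the unhindered primary alcohol to the iodide by SN2 displacement of the oxyphosphonium group.

Step 15
Reactants: 22 (S)-{[(4-iodo-2-methylbutoxy)methyl]}benzene; 23 methyl acetoacetate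
Product: 24 methyl (5S)-2-acetyl-6-(benzyloxy)-5-methylhexanoate (both C2 epimers)
Conditions: NaH, 23 (2.5 equiv), THF/DMF, 0 to 60 °C
Reagents that add atoms: none
Why: Acetoacetic ester C-alkylation of the sodium enolate with a primary iodide by SN2, with excess keto ester to suppress dialkylation; the new C2 centre is not controlled and is lost when the pyrone forms.

Step 16
Reactants: 24 methyl (5S)-2-acetyl-6-(benzyloxy)-5-methylhexanoate
Product: 26 3-[(3S)-4-(benzyloxy)-3-methylbutyl]-4-hydroxy-2H-pyran-2-one, via formyl keto ester 25 (not isolated)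
Conditions: LiN(i-Pr)2 (3 equiv), THF, −78 to 0 °C; HCO2Me, −78 to 0 °C; AcOH quench; then DBU, toluene, 80 °C
Reagents that add atoms: methyl formate, COC=O
Why: The β-keto ester dianion reacts at its terminal carbon in a Claisen formylation, and the resulting Z-enol oxygen lactonises onto the methyl ester under amidine base, as in the known cyclisation of 3,5-dioxo esters to 4-hydroxy-2-pyrones.

Step 17
Reactants: 26 3-[(3S)-4-(benzyloxy)-3-methylbutyl]-4-hydroxy-2H-pyran-2-one
Product: 27 4-(benzyloxy)-3-[(3S)-4-(benzyloxy)-3-methylbutyl]-2H-pyran-2-one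
Conditions: BnBr, K2CO3, DMF, rt
Reagents that add atoms: benzyl bromide, BrCc1ccccc1
Why: O-alkylation of the vinylogous acid under carbonate conditions should favour the conjugated 4-alkoxy-2-pyrone, and any 2-benzyloxy-4-pyranone isomer would be removed by chromatography.

Step 18
Reactants: 14 3-(benzyloxy)-2-ethynyl-5,6-dimethoxy-7-[(triisopropylsilyl)oxy]-4H-chromen-4-one; 27 4-(benzyloxy)-3-[(3S)-4-(benzyloxy)-3-methylbutyl]-2H-pyran-2-one
Product: 29 3-(benzyloxy)-2-{4-(benzyloxy)-3-[(3S)-4-(benzyloxy)-3-methylbutyl]phenyl}-5,6-dimethoxy-7-[(triisopropylsilyl)oxy]-4H-chromen-4-one, via bicyclic lactone 28 (not isolated)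
Conditions: 27 (1.5 equiv), BHT (cat.), 1,2-dichlorobenzene, sealed tube, 190 °C
Reagents that add atoms: none
Why: Thermal Diels–Alder addition of the alkyne across C3 and C6 of the pyrone gives the bridged lactone 28, which loses CO2 by retro-[4+2] under the same conditions and aromatises. The closest known reaction type is the cycloaddition of 2-pyrones, 4-alkoxy-2-pyrones included, with acceptor-conjugated alkynes to give benzenes with extrusion of CO2. Ring B is closed in an intermolecular [4+2] mode in which C2'–C3' (terminal alkyne carbon to pyrone C3) and C1'–C6' (internal alkyne carbon to pyrone C6) form in one asynchronous step, and the arene is released by cycloreversion. No stereocentre of the product is created: the two bridgehead centres of 28 form without control and vanish on CO2 loss, and the side-chain centre is remote and untouched. The step needs regioselectivity, which is secured electronically because the C4 benzyloxy group and the ring oxygen put the largest HOMO coefficient on pyrone C3 while conjugation through chromone C2=C3–C4=O makes the terminal alkyne carbon the electrophilic end, and sterically because the substituted C3 meets the unsubstituted alkyne terminus. The silyl and benzyl ethers are thermally inert, and excess pyrone with a radical inhibitor should hold back alkyne oligomerisation.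

Step 19
Reactants: 29 3-(benzyloxy)-2-{4-(benzyloxy)-3-[(3S)-4-(benzyloxy)-3-methylbutyl]phenyl}-5,6-dimethoxy-7-[(triisopropylsilyl)oxy]-4H-chromen-4-one
Product: 30 3-(benzyloxy)-2-{4-(benzyloxy)-3-[(3S)-4-(benzyloxy)-3-methylbutyl]phenyl}-7-hydroxy-5,6-dimethoxy-4H-chromen-4-one
Conditions: TBAF, AcOH, THF, 0 °C
Reagents that add atoms: none
Why: Fluoride cleaves the Si–O bond of the aryl silyl ether, and the acetic acid buffer keeps the chromone away from strongly basic fluoride or phenoxide.

Step 20
Reactants: 30 3-(benzyloxy)-2-{4-(benzyloxy)-3-[(3S)-4-(benzyloxy)-3-methylbutyl]phenyl}-7-hydroxy-5,6-dimethoxy-4H-chromen-4-one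
Product: 31 3,7-dihydroxy-2-{4-hydroxy-3-[(3S)-4-hydroxy-3-methylbutyl]phenyl}-5,6-dimethoxy-4H-chromen-4-one
Conditions: H2 (1 atm), Pd/C, EtOAc/MeOH, rt
Reagents that add atoms: none
Why: Catalytic hydrogenolysis should remove the two aryl benzyl ethers and the primary alkyl benzyl ether while the tetrasubstituted C2=C3 bond of the flavonol, the methyl ethers and the stereocentre are unaffected.

**Compound list**

1 | 3-hydroxy-4,5-dimethoxybenzaldehyde | COc1cc(C=O)cc(O)c1OC | starting material
2 | 3,4-dimethoxy-5-[(triisopropylsilyl)oxy]benzaldehyde | COc1cc(C=O)cc(O[Si](C(C)C)(C(C)C)C(C)C)c1OC | intermediate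
3 | 3,4-dimethoxy-5-[(triisopropylsilyl)oxy]phenyl formate | COc1cc(OC=O)cc(O[Si](C(C)C)(C(C)C)C(C)C)c1OC | intermediate
4 | 3,4-dimethoxy-5-[(triisopropylsilyl)oxy]phenol | COc1cc(O)cc(O[Si](C(C)C)(C(C)C)C(C)C)c1OC | intermediate
5 | 1,2-dimethoxy-5-(methoxymethoxy)-3-[(triisopropylsilyl)oxy]benzene | COCOc1cc(OC)c(OC)c(O[Si](C(C)C)(C(C)C)C(C)C)c1 | intermediate
6 | 2-(benzyloxy)-N-methoxy-N-methylacetamide | CON(C)C(=O)COCc1ccccc1 | starting material
7 | {2,3-dimethoxy-6-(methoxymethoxy)-4-[(triisopropylsilyl)oxy]phenyl}lithium | [Li]c1c(OCOC)cc(O[Si](C(C)C)(C(C)C)C(C)C)c(OC)c1OC | intermediate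
8 | 2-(benzyloxy)-1-{2,3-dimethoxy-6-(methoxymethoxy)-4-[(triisopropylsilyl)oxy]phenyl}ethan-1-one | COCOc1cc(O[Si](C(C)C)(C(C)C)C(C)C)c(OC)c(OC)c1C(=O)COCc1ccccc1 | intermediate
9 | diethyl oxalate | CCOC(=O)C(=O)OCC | starting material
10 | ethyl 3-(benzyloxy)-4-{2,3-dimethoxy-6-(methoxymethoxy)-4-[(triisopropylsilyl)oxy]phenyl}-2,4-dioxobutanoate (lithium enolate in the flask) | CCOC(=O)C(=O)C(OCc1ccccc1)C(=O)c1c(OCOC)cc(O[Si](C(C)C)(C(C)C)C(C)C)c(OC)c1OC | intermediate
11 | ethyl 3-(benzyloxy)-5,6-dimethoxy-4-oxo-7-[(triisopropylsilyl)oxy]-4H-chromene-2-carboxylate | CCOC(=O)c1oc2cc(O[Si](C(C)C)(C(C)C)C(C)C)c(OC)c(OC)c2c(=O)c1OCc1ccccc1 | intermediate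
12 | 3-(benzyloxy)-2-(hydroxymethyl)-5,6-dimethoxy-7-[(triisopropylsilyl)oxy]-4H-chromen-4-one | OCc1oc2cc(O[Si](C(C)C)(C(C)C)C(C)C)c(OC)c(OC)c2c(=O)c1OCc1ccccc1 | intermediate
13 | 3-(benzyloxy)-5,6-dimethoxy-4-oxo-7-[(triisopropylsilyl)oxy]-4H-chromene-2-carbaldehyde | O=Cc1oc2cc(O[Si](C(C)C)(C(C)C)C(C)C)c(OC)c(OC)c2c(=O)c1OCc1ccccc1 | intermediate
14 | 3-(benzyloxy)-2-ethynyl-5,6-dimethoxy-7-[(triisopropylsilyl)oxy]-4H-chromen-4-one | C#Cc1oc2cc(O[Si](C(C)C)(C(C)C)C(C)C)c(OC)c(OC)c2c(=O)c1OCc1ccccc1 | intermediate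
15 | methyl (R)-3-hydroxy-2-methylpropanoate | COC(=O)[C@H](C)CO | starting material
16 | methyl (R)-3-(benzyloxy)-2-methylpropanoate | COC(=O)[C@H](C)COCc1ccccc1 | intermediate
17 | (S)-3-(benzyloxy)-2-methylpropan-1-ol | OC[C@H](C)COCc1ccccc1 | intermediate
18 | (R)-3-(benzyloxy)-2-methylpropanal | O=C[C@H](C)COCc1ccccc1 | intermediate
19 | (S)-{[(2-methylbut-3-en-1-yl)oxy]methyl}benzene | C=C[C@H](C)COCc1ccccc1 | intermediate
20 | 9-[(3S)-4-(benzyloxy)-3-methylbutyl]-9-borabicyclo[3.3.1]nonane | B1(CC[C@H](C)COCc2ccccc2)C2CCCC1CCC2 | intermediate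
21 | (S)-4-(benzyloxy)-3-methylbutan-1-ol | OCC[C@H](C)COCc1ccccc1 | intermediate
22 | (S)-{[(4-iodo-2-methylbutoxy)methyl]}benzene | ICC[C@H](C)COCc1ccccc1 | intermediate
23 | methyl acetoacetate | COC(=O)CC(C)=O | starting material
24 | methyl (5S)-2-acetyl-6-(benzyloxy)-5-methylhexanoate (both C2 epimers) | COC(=O)C(CC[C@H](C)COCc1ccccc1)C(C)=O | intermediate
25 | methyl 2-[(3S)-4-(benzyloxy)-3-methylbutyl]-3,5-dioxopentanoate (enol tautomers) | COC(=O)C(CC[C@H](C)COCc1ccccc1)C(=O)CC=O | intermediate
26 | 3-[(3S)-4-(benzyloxy)-3-methylbutyl]-4-hydroxy-2H-pyran-2-one | O=c1occc(O)c1CC[C@H](C)COCc1ccccc1 | intermediate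
27 | 4-(benzyloxy)-3-[(3S)-4-(benzyloxy)-3-methylbutyl]-2H-pyran-2-one | O=c1occc(OCc2ccccc2)c1CC[C@H](C)COCc1ccccc1 | intermediate
28 | 5-(benzyloxy)-4-[(3S)-4-(benzyloxy)-3-methylbutyl]-7-{3-(benzyloxy)-5,6-dimethoxy-4-oxo-7-[(triisopropylsilyl)oxy]-4H-chromen-2-yl}-2-oxabicyclo[2.2.2]octa-5,7-dien-3-one (bridgeheads unassigned) | O=C1OC2C=C(OCc3ccccc3)C1(CC[C@H](C)COCc1ccccc1)C=C2c1oc2cc(O[Si](C(C)C)(C(C)C)C(C)C)c(OC)c(OC)c2c(=O)c1OCc1ccccc1 | intermediate
29 | 3-(benzyloxy)-2-{4-(benzyloxy)-3-[(3S)-4-(benzyloxy)-3-methylbutyl]phenyl}-5,6-dimethoxy-7-[(triisopropylsilyl)oxy]-4H-chromen-4-one | COc1c(O[Si](C(C)C)(C(C)C)C(C)C)cc2oc(-c3ccc(OCc4ccccc4)c(CC[C@H](C)COCc4ccccc4)c3)c(OCc3ccccc3)c(=O)c2c1OC | intermediate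
30 | 3-(benzyloxy)-2-{4-(benzyloxy)-3-[(3S)-4-(benzyloxy)-3-methylbutyl]phenyl}-7-hydroxy-5,6-dimethoxy-4H-chromen-4-one | COc1c(O)cc2oc(-c3ccc(OCc4ccccc4)c(CC[C@H](C)COCc4ccccc4)c3)c(OCc3ccccc3)c(=O)c2c1OC | intermediate
31 | 3,7-dihydroxy-2-{4-hydroxy-3-[(3S)-4-hydroxy-3-methylbutyl]phenyl}-5,6-dimethoxy-4H-chromen-4-one | COc1c(O)cc2oc(-c3ccc(O)c(CC[C@H](C)CO)c3)c(O)c(=O)c2c1OC | target

**Step count and risks**

Total step count: 20 (steps 1–8 chromone branch, steps 9–17 pyrone branch, steps 18–20 after convergence).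
Longest linear sequence: 12 steps (steps 9–20, from the Roche ester 15).

Steps most likely to fail:

1. Step 18. The cycloaddition between a donor-substituted pyrone and an only moderately activated alkyne may be slower than thermal oligomerisation of the conjugated terminal alkyne, or the pyrone may degrade before ring B closes. The fallback sets out from ketone 8 and alkene 19 and returns at 29, with ring B carried in preformed. Commercial methyl 3-bromo-4-hydroxybenzoate would be benzylated (BnBr, K2CO3, DMF) to methyl 4-(benzyloxy)-3-bromobenzoate F1. Alkylborane 20, made from 19 as in step 13 but not oxidised, would be joined to F1 by B-alkyl Suzuki–Miyaura coupling (PdCl2(dppf), aq. K3PO4, DMF/THF, 60 °C) to give methyl 4-(benzyloxy)-3-[(3S)-4-(benzyloxy)-3-methylbutyl]benzoate F2. Crossed Claisen condensation of the lithium enolate of 8 (LiN(SiMe3)2, THF, −78 °C to rt) with F2 would give 2-(benzyloxy)-1-{4-(benzyloxy)-3-[(3S)-4-(benzyloxy)-3-methylbutyl]phenyl}-3-{2,3-dimethoxy-6-(methoxymethoxy)-4-[(triisopropylsilyl)oxy]phenyl}propane-1,3-dione F3. Aqueous HCl in EtOH at 60 °C would then remove the MOM group and close ring C by cyclodehydration to 29.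

2. Step 8. The lithiated diazomethane or the lithium silanolate released may attack the chromone at C2 or C4, add to the newly formed activated alkyne, or cleave the silyl ether at O7. The fallback sets out from aldehyde 13 and returns at alkyne 14. Wittig reaction with bromomethylenetriphenylphosphorane (from (bromomethyl)triphenylphosphonium bromide and NaN(SiMe3)2, THF, −78 °C) would give 3-(benzyloxy)-2-[(Z)-2-bromoethenyl]-5,6-dimethoxy-7-[(triisopropylsilyl)oxy]-4H-chromen-4-one F4, and anti-elimination of HBr with DBU (toluene, 60 °C) would give 14.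

3. Step 16. The γ-formylation may stall because the more acidic product protonates unreacted dianion, and the β-keto aldehyde may deformylate or self-condense before the lactone closes. The fallback sets out from iodide 22 and returns at 26. The sodium enolate of commercial methyl 5,5-dimethoxy-3-oxopentanoate (NaH, THF/DMF, 0 to 60 °C) would be C-alkylated with 22 to give methyl 2-[(3S)-4-(benzyloxy)-3-methylbutyl]-5,5-dimethoxy-3-oxopentanoate F5. Aqueous TFA would unmask the aldehyde to give 25, which would be lactonised with DBU as in step 16 to give 26.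

**Further compounds**

F1 | step 18 | methyl 4-(benzyloxy)-3-bromobenzoate | COC(=O)c1ccc(OCc2ccccc2)c(Br)c1
F2 | step 18 | methyl 4-(benzyloxy)-3-[(3S)-4-(benzyloxy)-3-methylbutyl]benzoate | COC(=O)c1ccc(OCc2ccccc2)c(CC[C@H](C)COCc2ccccc2)c1
F3 | step 18 | 2-(benzyloxy)-1-{4-(benzyloxy)-3-[(3S)-4-(benzyloxy)-3-methylbutyl]phenyl}-3-{2,3-dimethoxy-6-(methoxymethoxy)-4-[(triisopropylsilyl)oxy]phenyl}propane-1,3-dione | COCOc1cc(O[Si](C(C)C)(C(C)C)C(C)C)c(OC)c(OC)c1C(=O)C(OCc1ccccc1)C(=O)c1ccc(OCc2ccccc2)c(CC[C@H](C)COCc2ccccc2)c1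
F4 | step 8 | 3-(benzyloxy)-2-[(Z)-2-bromoethenyl]-5,6-dimethoxy-7-[(triisopropylsilyl)oxy]-4H-chromen-4-one | Br/C=C\c1oc2cc(O[Si](C(C)C)(C(C)C)C(C)C)c(OC)c(OC)c2c(=O)c1OCc1ccccc1
F5 | step 16 | methyl 2-[(3S)-4-(benzyloxy)-3-methylbutyl]-5,5-dimethoxy-3-oxopentanoate | COC(=O)C(CC[C@H](C)COCc1ccccc1)C(=O)CC(OC)OC
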